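How much product and crystals will stand in this flask at the end, and how near to saturation will its coupling partner be?

the same everywhere: starting material 0.80 M

| charge | solid reagent | initiator | remark | time |
|---|---|---|---|---|
| Friday's | 0.80 equiv | 21 mol% | run made earlier |  |
| Monday's | 0.80 equiv | 33 mol% | run made earlier |  |
| flask | 0.800 equiv | 15 mol% |  | 15 h |

- Friday's (time / h: product / %, crystals / %): 1.50: 0, 0; 3.00: 0.3, 0.2; 5.00: 1.4, 0; 6.00: 1.6, 0.1; 8.00: 2.2, 0; 10.0: 2.8, 0.1; 12.0: 2.6, 0.4
- Monday's (time / h: product / %, crystals / %): 1.00: 0.1, 0.7; 1.33: 0.2, 0; 2.00: 0.7, 0; 3.00: 0.3, 0.1; 5.00: 0.3, 0.1; 8.00: 1.9, 0; 12.0: 2.8, 0.6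

(scatter of a reading: 0.3 percentage points)

- what is said of product includes crystals
- solid reagent, crystals is a solid; its amount is given per volume of the solution
- the earlier runs were read with a standard deviation of 0.3 percentage points
- at the start none of the solid reagent is in solution
- coupling partner is what solid reagent becomes in solution

1. product and crystals together at 15 h, in percent of the starting material charged
2. concentration of coupling partner in solution at 15 h, in percent of saturation

You have two earlier runs, Friday's and Monday's, that differ in initiator, 21 mol% against 33 mol%. At 12.0 h they read 2.6% and 2.8% of product, a gap of 0.2 percentage points between readings that each carry a standard deviation of 0.3 points, although Monday's run had 1.57 times the initiator. So in these two runs the pace does not seem to follow the initiator, and I look upstream to the solid reagent: if coupling partner is taken up as it arrives, then dissolution is the rate-limiting step and product grows in a straight line. The feed rate, the concentration of product gained per hour, taken as the mean of those two readings divided by their time, is 0.00180 M h⁻¹. The flask's 15 mol% of initiator lies below both runs, so carrying the feed rate over is my assumption. Over 15 h it gives 3.37% of the starting material, which costs 4.22% of the solid reagent charged, so the supply should hold. No reading shows the solubility, but I commit to a coupling partner low against saturation, taken up as it comes. The forecast gives 3.6% and 90% of saturation, reasoning that “Little is consumed, so the solution should approach saturation”; we are close on product and part on coupling partner.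

The flask gives 3.57% of product and crystals, with coupling partner at 0% of saturation.

    initiator → 2 initiating radical (k = 1.60 × 10⁻⁴ min⁻¹)
    starting material + initiating radical ⇌ chain carrier (K = 12000 M⁻¹, k = 14000 M⁻¹ s⁻¹)
    coupling partner + chain carrier → product + initiating radical (k = 6.00 × 10⁵ M⁻¹ min⁻¹)
    2 initiating radical → ended chains (k = 1.40 × 10⁹ M⁻¹ s⁻¹)
    solid reagent ⇌ coupling partner, rate k5*(cs5 - [coupling partner]) while solid is left; crystals form when [coupling partner] > cs5 (solubility = 0.0690 M, k = 4.60 × 10⁻⁴ min⁻¹)
    coupling partner → decomposed reagent (k = 0.00210 min⁻¹)
    crystals ⇌ product, rate k7*(cs7 - [product]) while solid is left; crystals form when [product] > cs7 (solubility = 0.280 M, k = 0.0320 min⁻¹)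

In this flask coupling partner stands at 4.08 × 10⁻⁷ M at 15.0 h, while 3.57% of the starting material charged is the most that dissolution can deliver by then into a solution kept empty, and the flask's product and crystals together match that figure. Now take the feed rate to the same flask left until 2.5 d: it gives 13.5% of the starting material, and that flask stands at 14.3% of product and crystals.

The numbers in the tables come from a simulation with constants of no real substance; noise was put on by code.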